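The readings were generated by integration for an exercise; noise was put on by code.

I followed the coupling partner.

in all of them: free catalyst 0.1 mol%
- north-west: substrate 0.016 M; coupling partner 1.2 equiv; run made earlier
- south: substrate 0.18 M; coupling partner 1.2 equiv; run made earlier
- west: substrate 0.050 M; coupling partner 2.6 equiv; run made earlier
- epsilon: substrate 0.050 M; coupling partner 1.20 equiv; time 40 h
- alpha: substrate 0.20 M; coupling partner 4.80 equiv; time 40 h
- zeta: substrate 0.030 M; coupling partner 1.80 equiv; time 40 h
- delta: substrate 0.10 M; coupling partner 0.800 equiv; time 40 h

| run | time / h | product / % | substrate / % |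
|---|---|---|---|
| north-west | 10.0 | 9.4 | 90.7 |
| north-west | 20.0 | 17.8 | 81.8 |
| north-west | 30.0 | 25.3 | 74.6 |
| north-west | 40.0 | 32.4 | 67.4 |
| south | 5.00 | 18.3 | 81.8 |
| south | 15.0 | 50.3 | 49.6 |
| south | 25.0 | 74.9 | 24.9 |
| south | 40.0 | 84.2 | 15.6 |
| west | 3.00 | 6.2 | 93.5 |
| west | 8.00 | 16.7 | 82.9 |
| west | 15.0 | 29.9 | 70.5 |
| west | 40.0 | 64.2 | 35.5 |

(each reading ± 0.3 percentage points)



- the flasks put in order of amount of product, in percent of the substrate charged, best first, at 40 h (epsilon / alpha / zeta / delta)
- the same order at 12 d (epsilon / alpha / zeta / delta)
- the amount of product, in percent of the substrate charged of the flask you put first, at 40 h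
- the amount of product, in percent of the substrate charged of the flask you put last, at 40 h

I read the south run row by row. Between 5.00 h and 25.0 h its product rose at an average r = 0.0283 h⁻¹, as a fraction of the substrate charged. From there to 40.0 h the rise was 0.00620 h⁻¹, slower, although 15.6% of the substrate remained. South had been charged 1.2 equiv of partner and held 84.2% of product, so I wrote the partner's balance. If the flask had stalled for want of partner, 35.8% of the substrate's amount in partner had left without giving product.

At rate r, that product took t_s = 29.8 h. Unbound partner falling to nothing averages about half its charge over that time. I therefore defined the waste constant k_d, the fraction of unbound partner lost per hour without giving product, and the balance gave 0.0201 h⁻¹.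

For a charge E in equivalents, the same balance gives a ceiling Y = E/(1 + w), with w = k_d·E/(2·r). I took the product at time t as the smaller of r·t and Y.

Delta has substrate near south's middle range, so I used south's r. Its partner is the limiting reagent, at 0.800 equiv, and its ceiling came to 62.3%. Epsilon shares west's concentration, so with 0.0197 h⁻¹ its ceiling was 74.6%. For zeta I took the geometric mean of the west and north-west rates, 0.0126 h⁻¹, which gave a ceiling of 74.2% but 50.4% by 40 h. Alpha's ceiling, 178%, stood above the substrate. My order at 40 h was therefore alpha, epsilon, delta, zeta, and at 12 d alpha first, delta last, with epsilon and zeta too close to part.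

The forecast differed. It gave alpha > delta > epsilon > zeta at 40 h, with 82% and 49%, and zeta > epsilon > alpha > delta at 12 d. Of south's stall it said: “I read it as catalyst loss or product inhibition at high product.”

The flasks gave alpha > epsilon > delta > zeta, with 96.0% and 49.1%, and alpha > zeta > epsilon > delta at 12 d.

    coupling partner → decomposed reagent (k = 7.00 × 10⁻⁶ s⁻¹)
    substrate + catalyst intermediate B ⇌ catalyst intermediate C (K = 70.0 M⁻¹, k = 0.850 M⁻¹ s⁻¹)
    catalyst intermediate C → free catalyst + product (k = 0.0210 s⁻¹)
    coupling partner + free catalyst → catalyst intermediate A (k = 8.20 M⁻¹ s⁻¹)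
    catalyst intermediate A ⇌ catalyst intermediate B (K = 0.640, k = 0.0450 s⁻¹)

Delta reached 59.5% against my ceiling of 62.3%, with 0% of its partner left and 0.0205 M of decomposed reagent. I then took the neighbouring flask, alpha with 0.025 mol% of free catalyst. My estimate of k_d, read from south, put the share of the partner escaping waste by 40 h at 44.8%. The product of 36.1% in that flask took 7.53% of the partner charge, so my reckoning left 37.3%. That flask held, unbound, 32%.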